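**Retrosynthetic overview**

1. Endgame: the C8 ester, the C8/C9 cis-diol (OsO4, anti to the C7 ester) and the C7 angelate are installed on 7-silyloxy-longipina-2,8-dien-1-one.
2. Enone ring: the C1–C2 bond is formed by a Lewis-acid type-2 carbonyl-ene reaction of a bicyclo[4.1.1]octene carrying CHO on C11 and isopropenyl on C4. Enabling feature: both groups sit cis-1,3 on the cyclobutane C10–C11–C5–C4, on the face opposite the C6–C9 bridge, so the seven-membered ring holds them pseudo-diaxial and within bonding distance; the isopropenyl group has two equivalent termini, so no alkene geometry has to be made.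
3. Seven-membered ring: ring-closing metathesis (C8=C9) between a C10 vinyl group and a C7 vinyl carbinol; C7 is set by catalyst-controlled vinylzinc addition to a neopentyl aldehyde.
4. Cyclobutane with all four ring stereocentres: vinylketene + 5,5-dimethylcyclopentadiene [2+2], then exo-methylation. The cyclopentene is a temporary ring; cleaving its C=C releases the C1 and C7 aldehydes, and the cyclobutanone becomes acetyl, then isopropenyl. Resolution is by a chiral acetal.
5. Ring order: four-membered ring (with temporary five-membered ring) → seven-membered ring → six-membered enone ring.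

Key step: step 14

Remark: atom labels C1–C11 in the prose are the longipinane positions of the target (C1 ketone, C2=C3 alkene, C4/C5/C10/C11 cyclobutane, C6 gem-dimethyl carbon, C7–C9 oxygenated carbons).
Remark: compounds 6–13 are racemic; their SMILES show the enantiomer carried on after the resolution in step 8.
Remark: the 2-methylbutanoate centre of the target is R, so (R)-2-methylbutanoic acid is used.
Assumption: 4,4-dimethylcyclopent-2-en-1-one, crotonyl chloride, (2R,3R)-butane-2,3-diol, (+)-MIB, angelic anhydride and (R)-2-methylbutanoic acid are purchased.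

**Route**

Step 1
Reactants: 1 4,4-dimethylcyclopent-2-en-1-one
Product: 2 4,4-dimethylcyclopent-2-en-1-one p-toluenesulfonylhydrazone
Conditions: TsNHNH2, MeOH, cat. AcOH, rt
Reagents that add atoms: p-toluenesulfonyl hydrazide, Cc1ccc(cc1)S(=O)(=O)NN
Why: Acid-catalysed hydrazone formation from a ketone and a sulfonyl hydrazide gives the Shapiro substrate; no stereocentre is formed.

Step 2
Reactants: 2 4,4-dimethylcyclopent-2-en-1-one p-toluenesulfonylhydrazone
Product: 3 5,5-dimethylcyclopenta-1,3-diene
Conditions: MeLi (2.2 equiv), Et2O, 0 °C → rt; H2O; product distilled with the solvent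
Reagents that add atoms: none
Why: Shapiro reaction: deprotonation at the saturated α′-CH2, loss of sulfinate and N2 and protonation of the vinyllithium should give the diene, whose gem-dimethyl group blocks 1,5-hydrogen shifts.

Step 3
Reactants: 3 5,5-dimethylcyclopenta-1,3-diene, 4 (E)-but-2-enoyl chloride
Product: 6 rac-4,4-dimethyl-7-endo-vinylbicyclo[3.2.0]hept-2-en-6-one, via vinylketene 5 (not isolated)
Conditions: Et3N, excess 3, CH2Cl2, slow addition of 4, 0 °C → rt
Reagents that add atoms: none
Why: 1,4-Dehydrochlorination gives vinylketene, which should add to the cyclic diene in a ketene–alkene [2+2] cycloaddition; the ketene carbonyl carbon bonds to the diene terminus next to CMe2, the ring fusion is cis, and the single ketene substituent ends endo, as is usual for aldoketenes.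

Step 4
Reactants: 6 rac-4,4-dimethyl-7-endo-vinylbicyclo[3.2.0]hept-2-en-6-one
Product: 7 rac-4,4,7-trimethyl-7-vinylbicyclo[3.2.0]hept-2-en-6-one (methyl exo; vinyl endo)
Conditions: LiN(i-Pr)2, THF, −78 °C; MeI, −78 → −20 °C; kept below 25 °C
Reagents that add atoms: iodomethane, CI
Why: α-Alkylation of the cyclobutanone dienolate from the convex exo face should place methyl exo and leave vinyl endo, which fixes the quaternary C10 centre relative to the ring fusion.

Step 5
Reactants: 7 rac-4,4,7-trimethyl-7-vinylbicyclo[3.2.0]hept-2-en-6-one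
Product: 8 rac-4,4,7-trimethyl-7-vinylbicyclo[3.2.0]hept-2-ene-6-carbonitrile (both C6 epimers)
Conditions: TosMIC, t-BuOK, DME, EtOH (2 equiv), 0 → 25 °C; aq. NH4Cl
Reagents that add atoms: p-toluenesulfonylmethyl isocyanide, Cc1ccc(cc1)S(=O)(=O)C[N+]#[C-]
Why: van Leusen reductive cyanation homologates ketones flanked by a quaternary carbon (as in 17-oxo steroids) to nitriles, and the strained cyclobutanone carbonyl is a good acceptor; the new centre is set in step 6.

Step 6
Reactants: 8 rac-4,4,7-trimethyl-7-vinylbicyclo[3.2.0]hept-2-ene-6-carbonitrile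
Product: 10 rac-1-(4,4,7-trimethyl-7-vinylbicyclo[3.2.0]hept-2-en-6-yl)ethan-1-one (acetyl exo), via ketimine 9 (not isolated)
Conditions: MeLi, Et2O, 0 °C; 1 M HCl, THF, rt; K2CO3, MeOH, rt
Reagents that add atoms: methyllithium, [Li]C; water, O
Why: Organolithium addition to the nitrile and hydrolysis of the imine give the methyl ketone, and base equilibration α to the ketone should place the acetyl group exo, trans to the five-membered ring and away from its gem-dimethyl carbon.

Step 7
Reactants: 10 rac-1-(4,4,7-trimethyl-7-vinylbicyclo[3.2.0]hept-2-en-6-yl)ethan-1-one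
Product: 13 rac-2-(2-acetyl-4-formyl-3-methyl-3-vinylcyclobutyl)-2-methylpropanal (all-trans), via diol 11 (not isolated), via cis-dialdehyde 12 (not isolated)
Conditions: OsO4 (2 mol%), NMO, acetone/H2O, 0 °C; NaIO4, THF/H2O, rt; DBU (0.1 equiv), CH2Cl2, 0 °C
Reagents that add atoms: N-methylmorpholine N-oxide, C[N+]1([O-])CCOCC1; water, O
Why: Upjohn dihydroxylation of the strained cyclopentene from its exo face (the endo vinyl group on the quaternary carbon is shielded) and periodate glycol cleavage open the temporary ring; base epimerization α to the new C11 aldehyde should give the all-trans cyclobutane, because the kinetic isomer has the formyl group cis to the bulky tertiary side chain.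

Step 8
Reactants: 13 rac-2-(2-acetyl-4-formyl-3-methyl-3-vinylcyclobutyl)-2-methylpropanal
Product: 14 2-[2-acetyl-4-((4R,5R)-4,5-dimethyl-1,3-dioxolan-2-yl)-3-methyl-3-vinylcyclobutyl]-2-methylpropanal (ring configured as in the target)
Conditions: (2R,3R)-butane-2,3-diol (1.0 equiv), PPTS (cat.), MgSO4, CH2Cl2, 0 °C → rt; chromatographic separation of the two diastereomers
Reagents that add atoms: (2R,3R)-butane-2,3-diol, C[C@@H](O)[C@@H](C)O
Why: Kinetic acetalization should take the ring-bound aldehyde and leave the α-quaternary aldehyde and the ketone; with an enantiopure C2-symmetric diol the racemate becomes two separable diastereomers (resolution through diastereomeric acetals), and the acetal of the unwanted cyclobutane enantiomer is removed at this point.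

Step 9
Reactants: 14 2-[2-acetyl-4-((4R,5R)-4,5-dimethyl-1,3-dioxolan-2-yl)-3-methyl-3-vinylcyclobutyl]-2-methylpropanal
Product: 15 1-[3-((4R,5R)-4,5-dimethyl-1,3-dioxolan-2-yl)-2-((3R)-3-hydroxy-2-methylpent-4-en-2-yl)-4-methyl-4-vinylcyclobutyl]ethan-1-one (vinyl carbinol at C7)
Conditions: Zn(CH=CH2)2, (+)-MIB (10 mol%), toluene/hexane, 0 °C; aq. NH4Cl
Reagents that add atoms: divinylzinc, C=C[Zn]C=C
Why: Amino-alcohol-catalysed asymmetric vinylzinc addition to the α-quaternary aldehyde should deliver vinyl to the Re face under catalyst control, giving the R carbinol that becomes 7S in the target; ketone and acetal do not react with the organozinc.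

Step 10
Reactants: 15 the (3R)-allylic alcohol
Product: 16 tert-butyldimethylsilyl ether of 15
Conditions: TBSOTf (1.1 equiv), 2,6-lutidine, CH2Cl2, −78 °C
Reagents that add atoms: tert-butyldimethylsilyl trifluoromethanesulfonate, CC(C)(C)[Si](C)(C)OS(=O)(=O)C(F)(F)F
Why: Silyl triflate silylation protects the hindered secondary alcohol at low temperature and with little excess reagent, where acetal and ketone should be untouched.

Step 11
Reactants: 16 the silyl ether diene
Product: 17 7-acetyl-4-(tert-butyldimethylsilyloxy)-8-((4R,5R)-4,5-dimethyl-1,3-dioxolan-2-yl)-1,5,5-trimethylbicyclo[4.1.1]oct-2-ene (both one-carbon-bridge substituents anti to the four-carbon bridge)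
Conditions: second-generation Hoveyda–Grubbs catalyst (10 mol%), toluene (2 mM), 80 °C, argon sparge
Reagents that add atoms: none
Why: Ring-closing metathesis of the two cis-1,3 vinyl arms should close the seven-membered ring as the cis C8=C9 alkene, with ethene removal driving it; no stereocentre changes.

Step 12
Reactants: 17 the bicyclo[4.1.1]octene methyl ketone
Product: 18 4-(tert-butyldimethylsilyloxy)-8-((4R,5R)-4,5-dimethyl-1,3-dioxolan-2-yl)-7-isopropenyl-1,5,5-trimethylbicyclo[4.1.1]oct-2-ene
Conditions: Ph3PCH3Br, t-BuOK, toluene, 60 °C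
Reagents that add atoms: methyltriphenylphosphonium bromide, C[P+](c1ccccc1)(c1ccccc1)c1ccccc1.[Br-]
Why: Wittig methylenation under conditions used for hindered ketones converts acetyl into isopropenyl; any enolization should occur toward the methyl group, since an enolate toward C4 would place an exocyclic double bond on the cyclobutane bridge, so C4 keeps its configuration.

Step 13
Reactants: 18 the isopropenyl acetal
Product: 19 4-(tert-butyldimethylsilyloxy)-7-isopropenyl-1,5,5-trimethylbicyclo[4.1.1]oct-2-ene-8-carbaldehyde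
Conditions: PPTS, acetone/H2O (9:1), 50 °C
Reagents that add atoms: water, O
Why: Mild acid-catalysed acetal hydrolysis frees the C1 aldehyde without cleaving the hindered silyl ether or protonating the isopropenyl group; the aldehyde is used at once to limit epimerization at C11.

Step 14
Reactants: 19 4-(tert-butyldimethylsilyloxy)-7-isopropenyl-1,5,5-trimethylbicyclo[4.1.1]oct-2-ene-8-carbaldehyde
Product: 20 7-(tert-butyldimethylsilyloxy)longipina-3(12),8-dien-1-ol (both C1 epimers)
Conditions: Me2AlCl (2 equiv), CH2Cl2, −78 → −20 °C; aq. KNaC4H4O6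
Reagents that add atoms: none
Why: Me2AlCl binds the C1 aldehyde, the terminal CH2 of the C4 isopropenyl group attacks C1 while a hydrogen of the isopropenyl methyl passes to the carbonyl oxygen through a six-membered transition state, so C1–C2 forms in a concerted type-2 intramolecular carbonyl-ene reaction; the closest known case is the Me2AlCl-promoted cyclization of 5-methylhex-5-enal to 3-methylenecyclohexanol. The six-membered ring C11–C1–C2–C3–C4–C5 closes exo with respect to the carbonyl group and endo with respect to the alkene, turning the bicyclo[4.1.1]octene into the complete tricyclic longipinane skeleton with C1 oxygenated and C3 carrying its one-carbon substituent. The only new stereocentre is the C1 carbinol, formed as a mixture and removed by oxidation in step 15; C11 and C4 are already in place and are not touched. The step needs the ene pathway to win over Prins-type cation chemistry at C3 (a cyclobutylcarbinyl position prone to ring expansion) and over reaction at the C8=C9 alkene: the cis-1,3 pseudo-diaxial placement of formyl and isopropenyl enforced by the seven-membered ring gives a reacting distance no other alkene can reach, hydrogen transfer from C4 is excluded because it would give a bridgehead alkene, and the aluminium alkoxide formed with loss of methane leaves no free acid.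

Step 15
Reactants: 20 7-(tert-butyldimethylsilyloxy)longipina-3(12),8-dien-1-ol
Product: 22 7-(tert-butyldimethylsilyloxy)longipina-2,8-dien-1-one, via deconjugated enone 21 (not isolated)
Conditions: Dess–Martin periodinane, CH2Cl2, 0 °C → rt; then DBU (3 equiv), rt
Reagents that add atoms: none
Why: Dess–Martin oxidation gives the β,γ-unsaturated ketone, and base-mediated alkene isomerization through the C2 dienolate should move the exocyclic double bond into conjugation (the verbenone-type enone is the stable isomer); the bridgehead carbon C11 cannot enolize.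

Step 16
Reactants: 22 7-(tert-butyldimethylsilyloxy)longipina-2,8-dien-1-one
Product: 23 7-hydroxylongipina-2,8-dien-1-one
Conditions: n-Bu4NF, THF, 40 °C
Reagents that add atoms: none
Why: Fluoride desilylation frees the C7 alcohol; no ester is present yet, so the basic conditions are harmless.

Step 17
Reactants: 23 7-hydroxylongipina-2,8-dien-1-one, 24 angelic anhydride
Product: 25 7-angeloyloxylongipina-2,8-dien-1-one
Conditions: LiN(SiMe3)2 (1.05 equiv), THF, −78 °C; 24, −78 → 0 °C; aq. NH4Cl
Reagents that add atoms: none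
Why: Acylation of the lithium alkoxide with angelic anhydride esterifies hindered alcohols without a nucleophilic catalyst, which should avoid Z-to-E isomerization to the tiglate.

Step 18
Reactants: 25 7-angeloyloxylongipina-2,8-dien-1-one
Product: 26 7-angeloyloxy-8,9-dihydroxylongipin-2-en-1-one (8,9-cis-diol, trans to the C7 ester)
Conditions: OsO4 (5 mol%), NMO, acetone/H2O, 0 °C
Reagents that add atoms: N-methylmorpholine N-oxide, C[N+]1([O-])CCOCC1; water, O
Why: Upjohn dihydroxylation should take the isolated C8=C9 alkene before the two conjugated, electron-poor trisubstituted alkenes and add anti to the allylic C7 acyloxy group (the usual sense for osmylation next to an allylic oxygen substituent, reinforced by its bulk), setting C8 and C9.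

Step 19
Reactants: 26 7-angeloyloxy-8,9-dihydroxylongipin-2-en-1-one, 27 (R)-2-methylbutanoic acid
Product: 28 target, 7-angeloyloxy-9-hydroxy-8-[(2R)-2-methylbutanoyloxy]longipin-2-en-1-one
Conditions: EDC·HCl, DMAP (0.1 equiv), CH2Cl2, 0 °C
Reagents that add atoms: none
Why: Steglich esterification should acylate the C8 hydroxyl selectively, because the C9 hydroxyl is neopentyl (next to quaternary C10); the low temperature protects the acid's α-centre.

**Compound list**

1 | 4,4-dimethylcyclopent-2-en-1-one | CC1(C)CC(=O)C=C1 | starting material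
2 | 4,4-dimethylcyclopent-2-en-1-one p-toluenesulfonylhydrazone | CC1(C)CC(=NNS(=O)(=O)c2ccc(C)cc2)C=C1 | intermediate
3 | 5,5-dimethylcyclopenta-1,3-diene | CC1(C)C=CC=C1 | intermediate
4 | (E)-but-2-enoyl chloride (crotonyl chloride) | C/C=C/C(Cl)=O | starting material
5 | buta-1,3-dien-1-one (vinylketene) | C=CC=C=O | intermediate (not isolated)
6 | rac-4,4-dimethyl-7-endo-vinylbicyclo[3.2.0]hept-2-en-6-one, cis-fused | C=C[C@H]1[C@H]2C=CC(C)(C)[C@H]2C1=O | intermediate
7 | rac-4,4,7-trimethyl-7-vinylbicyclo[3.2.0]hept-2-en-6-one, 7-methyl exo, 7-vinyl endo | C=C[C@@]1(C)[C@H]2C=CC(C)(C)[C@H]2C1=O | intermediate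
8 | rac-4,4,7-trimethyl-7-vinylbicyclo[3.2.0]hept-2-ene-6-carbonitrile, both C6 epimers | C=C[C@@]1(C)[C@H]2C=CC(C)(C)[C@H]2C1C#N | intermediate
9 | rac-1-(4,4,7-trimethyl-7-vinylbicyclo[3.2.0]hept-2-en-6-yl)ethan-1-imine | C=C[C@@]1(C)[C@H]2C=CC(C)(C)[C@H]2C1C(C)=N | intermediate (not isolated)
10 | rac-1-(4,4,7-trimethyl-7-vinylbicyclo[3.2.0]hept-2-en-6-yl)ethan-1-one, acetyl exo, methyl exo, vinyl endo | C=C[C@@]1(C)[C@H]2C=CC(C)(C)[C@H]2[C@@H]1C(C)=O | intermediate
11 | rac-1-(2,3-dihydroxy-4,4,7-trimethyl-7-vinylbicyclo[3.2.0]heptan-6-yl)ethan-1-one, 2,3-exo-cis-diol | C=C[C@@]1(C)[C@H]2[C@H](O)[C@H](O)C(C)(C)[C@H]2[C@@H]1C(C)=O | intermediate (not isolated)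
12 | rac-2-(2-acetyl-4-formyl-3-methyl-3-vinylcyclobutyl)-2-methylpropanal, formyl cis to the propanal side chain (kinetic epimer) | C=C[C@@]1(C)[C@@H](C=O)[C@H]([C@@H]1C(C)=O)C(C)(C)C=O | intermediate (not isolated)
13 | rac-2-(2-acetyl-4-formyl-3-methyl-3-vinylcyclobutyl)-2-methylpropanal, vinyl and side chain on one face; acetyl, formyl and ring methyl on the other | C=C[C@@]1(C)[C@H](C=O)[C@H]([C@@H]1C(C)=O)C(C)(C)C=O | intermediate
14 | 2-[2-acetyl-4-((4R,5R)-4,5-dimethyl-1,3-dioxolan-2-yl)-3-methyl-3-vinylcyclobutyl]-2-methylpropanal, ring configured as in the target | C=C[C@@]1(C)[C@H](C2O[C@H](C)[C@@H](C)O2)[C@H]([C@@H]1C(C)=O)C(C)(C)C=O | intermediate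
15 | 1-[3-((4R,5R)-4,5-dimethyl-1,3-dioxolan-2-yl)-2-((3R)-3-hydroxy-2-methylpent-4-en-2-yl)-4-methyl-4-vinylcyclobutyl]ethan-1-one, ring as in 14 | C=C[C@@]1(C)[C@H](C2O[C@H](C)[C@@H](C)O2)[C@H]([C@@H]1C(C)=O)C(C)(C)[C@H](O)C=C | intermediate
16 | tert-butyldimethylsilyl ether of 15 | C=C[C@@]1(C)[C@H](C2O[C@H](C)[C@@H](C)O2)[C@H]([C@@H]1C(C)=O)C(C)(C)[C@H](O[Si](C)(C)C(C)(C)C)C=C | intermediate
17 | 7-acetyl-4-(tert-butyldimethylsilyloxy)-8-((4R,5R)-4,5-dimethyl-1,3-dioxolan-2-yl)-1,5,5-trimethylbicyclo[4.1.1]oct-2-ene, bridge substituents anti to the four-carbon bridge | CC(C)(C)[Si](C)(C)O[C@@H]1C=C[C@@]2(C)[C@H](C3O[C@H](C)[C@@H](C)O3)[C@H]([C@@H]2C(C)=O)C1(C)C | intermediate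
18 | 4-(tert-butyldimethylsilyloxy)-8-((4R,5R)-4,5-dimethyl-1,3-dioxolan-2-yl)-7-isopropenyl-1,5,5-trimethylbicyclo[4.1.1]oct-2-ene | CC(C)(C)[Si](C)(C)O[C@@H]1C=C[C@@]2(C)[C@H](C3O[C@H](C)[C@@H](C)O3)[C@H]([C@@H]2C(C)=C)C1(C)C | intermediate
19 | 4-(tert-butyldimethylsilyloxy)-7-isopropenyl-1,5,5-trimethylbicyclo[4.1.1]oct-2-ene-8-carbaldehyde, formyl and isopropenyl cis-1,3, anti to the four-carbon bridge | CC(C)(C)[Si](C)(C)O[C@@H]1C=C[C@@]2(C)[C@H](C=O)[C@H]([C@@H]2C(C)=C)C1(C)C | intermediate
20 | 7-(tert-butyldimethylsilyloxy)longipina-3(12),8-dien-1-ol, both C1 epimers | CC(C)(C)[Si](C)(C)O[C@@H]1C=C[C@@]2(C)[C@@H]3C(O)CC(=C)[C@H]2[C@@H]3C1(C)C | intermediate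
21 | 7-(tert-butyldimethylsilyloxy)longipina-3(12),8-dien-1-one | CC(C)(C)[Si](C)(C)O[C@@H]1C=C[C@@]2(C)[C@@H]3C(=O)CC(=C)[C@H]2[C@@H]3C1(C)C | intermediate (not isolated)
22 | 7-(tert-butyldimethylsilyloxy)longipina-2,8-dien-1-one | CC(C)(C)[Si](C)(C)O[C@@H]1C=C[C@@]2(C)[C@@H]3C(=O)C=C(C)[C@H]2[C@@H]3C1(C)C | intermediate
23 | 7-hydroxylongipina-2,8-dien-1-one | O[C@@H]1C=C[C@@]2(C)[C@@H]3C(=O)C=C(C)[C@H]2[C@@H]3C1(C)C | intermediate
24 | angelic anhydride, (Z)-2-methylbut-2-enoic anhydride | C/C=C(/C)C(=O)OC(=O)/C(C)=C\C | starting material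
25 | 7-angeloyloxylongipina-2,8-dien-1-one | C/C=C(/C)C(=O)O[C@@H]1C=C[C@@]2(C)[C@@H]3C(=O)C=C(C)[C@H]2[C@@H]3C1(C)C | intermediate
26 | 7-angeloyloxy-8,9-dihydroxylongipin-2-en-1-one | C/C=C(/C)C(=O)O[C@@H]1[C@@H](O)[C@@H](O)[C@@]2(C)[C@@H]3C(=O)C=C(C)[C@H]2[C@@H]3C1(C)C | intermediate
27 | (R)-2-methylbutanoic acid | OC(=O)[C@H](C)CC | starting material
28 | (4R,5S,7S,8S,9S,10R,11R)-7-angeloyloxy-9-hydroxy-8-[(2R)-2-methylbutanoyloxy]longipin-2-en-1-one | C/C=C(/C)C(=O)O[C@@H]1[C@@H](OC(=O)[C@H](C)CC)[C@@H](O)[C@@]2(C)[C@@H]3C(=O)C=C(C)[C@H]2[C@@H]3C1(C)C | target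

**Totals and risks**

Total step count: 19. Longest linear sequence: 19 steps (from 1).

Steps most likely to fail:

1. Step 11 (ring-closing metathesis). Both vinyl groups stand next to quaternary carbons and the product is a bridged ring that forces the cyclobutane into its diaxial pucker, so slow catalyst initiation and strain may let oligomerization or catalyst decay win. The fallback sets out from 16 and comes back at 17. Ozonolysis of both vinyl groups of 16 (O3, CH2Cl2/MeOH, −78 °C; Me2S) would give the dialdehyde F1. SmI2 (THF, t-BuOH, −78 °C → rt) would close the seven-membered ring by pinacol coupling of the two aldehydes to the cis-8,9-diol F2, whose configuration is immaterial. 1,1′-Thiocarbonyldiimidazole (toluene, 80 °C) would give the cyclic thionocarbonate F3, and Corey–Winter elimination with 1,3-dimethyl-2-phenyl-1,3,2-diazaphospholidine (THF, 40 °C) would return the cis alkene 17.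

2. Step 14 (carbonyl-ene closure). Ionization to a C3 cation followed by cyclobutane ring expansion, epimerization of the free aldehyde at C11 before closure, or failure to close the strained bridge may compete. The fallback sets out from 17 and comes back at 22. Hydrolysis of the acetal of 17 (PPTS, acetone/H2O) would give the keto-aldehyde F4. Intramolecular aldol condensation of the acetyl methyl group onto the C1 aldehyde (pyrrolidine, AcOH, benzene, 60 °C) would again form C1–C2 and give the transposed enone F5. MeLi (THF, −78 °C) would add 1,2 to give the tertiary allylic alcohol F6, and oxidative 1,3-transposition with pyridinium chlorochromate, (C5H5NH)[CrO3Cl], in CH2Cl2 (Babler–Dauben) would give 22.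

3. Step 18 (dihydroxylation with the angelate in place). Competing osmylation of the angelate or enone alkene, and weaker facial control by an ester than by a silyl ether, may erode selectivity. The fallback sets out from 22 and comes back at 26. Dihydroxylation of 22 (OsO4, NMO), anti to the bulky silyl ether, would give the diol F7. 2,2-Dimethoxypropane with PPTS would give the acetonide F8, and n-Bu4NF the alcohol F9. LiN(SiMe3)2 and angelic anhydride would give the angelate F10, and aqueous AcOH at 40 °C would remove the acetonide to give 26.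

Further compounds
F1 | step 11 | 2-[(3S)-3-(tert-butyldimethylsilyloxy)-2-methyl-4-oxobutan-2-yl]-1-acetyl-3-((4R,5R)-4,5-dimethyl-1,3-dioxolan-2-yl)-4-formyl-4-methylcyclobutane (dialdehyde from 16) | O=C[C@@]1(C)[C@H](C2O[C@H](C)[C@@H](C)O2)[C@H]([C@@H]1C(C)=O)C(C)(C)[C@H](O[Si](C)(C)C(C)(C)C)C=O
F2 | step 11 | 7-acetyl-4-(tert-butyldimethylsilyloxy)-8-((4R,5R)-4,5-dimethyl-1,3-dioxolan-2-yl)-1,5,5-trimethylbicyclo[4.1.1]octane-2,3-diol (cis-diol) | CC(C)(C)[Si](C)(C)O[C@@H]1[C@@H](O)[C@@H](O)[C@@]2(C)[C@H](C3O[C@H](C)[C@@H](C)O3)[C@H]([C@@H]2C(C)=O)C1(C)C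
F3 | step 11 | cyclic thionocarbonate of F2 | CC(C)(C)[Si](C)(C)O[C@@H]1[C@H]2OC(=S)O[C@H]2[C@@]3(C)[C@H](C4O[C@H](C)[C@@H](C)O4)[C@H]([C@@H]3C(C)=O)C1(C)C
F4 | step 14 | 7-acetyl-4-(tert-butyldimethylsilyloxy)-1,5,5-trimethylbicyclo[4.1.1]oct-2-ene-8-carbaldehyde | CC(C)(C)[Si](C)(C)O[C@@H]1C=C[C@@]2(C)[C@H](C=O)[C@H]([C@@H]2C(C)=O)C1(C)C
F5 | step 14 | 7-(tert-butyldimethylsilyloxy)-12-norlongipina-1,8-dien-3-one (transposed enone) | CC(C)(C)[Si](C)(C)O[C@@H]1C=C[C@@]2(C)[C@@H]3C=CC(=O)[C@H]2[C@@H]3C1(C)C
F6 | step 14 | 7-(tert-butyldimethylsilyloxy)longipina-1,8-dien-3-ol (tertiary allylic alcohol, both C3 epimers) | CC(C)(C)[Si](C)(C)O[C@@H]1C=C[C@@]2(C)[C@@H]3C=CC(C)(O)[C@H]2[C@@H]3C1(C)C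
F7 | step 18 | 7-(tert-butyldimethylsilyloxy)-8,9-dihydroxylongipin-2-en-1-one | CC(C)(C)[Si](C)(C)O[C@@H]1[C@@H](O)[C@@H](O)[C@@]2(C)[C@@H]3C(=O)C=C(C)[C@H]2[C@@H]3C1(C)C
F8 | step 18 | 8,9-O-isopropylidene derivative of F7 | CC(C)(C)[Si](C)(C)O[C@@H]1[C@H]2OC(C)(C)O[C@H]2[C@@]3(C)[C@@H]4C(=O)C=C(C)[C@H]3[C@@H]4C1(C)C
F9 | step 18 | 7-hydroxy-8,9-(isopropylidenedioxy)longipin-2-en-1-one | O[C@@H]1[C@H]2OC(C)(C)O[C@H]2[C@@]3(C)[C@@H]4C(=O)C=C(C)[C@H]3[C@@H]4C1(C)C
F10 | step 18 | 7-angeloyloxy-8,9-(isopropylidenedioxy)longipin-2-en-1-one | C/C=C(/C)C(=O)O[C@@H]1[C@H]2OC(C)(C)O[C@H]2[C@@]3(C)[C@@H]4C(=O)C=C(C)[C@H]3[C@@H]4C1(C)C
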